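**Retrosynthetic overview**

1. Target ⇐ (S)-[10]-gingerol by diacetylation and selective release of the phenol; no protecting group is used.
2. (S)-[10]-gingerol ⇐ a (6S)-3-vanillyl-6-nonyl-4-hydroxy-5,6-dihydro-2-pyranone. Water opens this β-keto lactone and the lactone carbon leaves as CO2, so the β-hydroxy ketone is never made by an aldol reaction.
3. The single stereocentre ⇐ enantioselective hydrogenation of the C5=C6 bond of the flat, aromatic 4-hydroxy-2-pyranone (the dearomatizing key step).
4. That pyranone ⇐ triacetic acid lactone, by octylation of its 6-methyl group (dianion) and reductive C3-benzylation with vanillin.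
5. Ring order: no ring is built. The pyranone ring is bought, dearomatized in step 3 and opened in step 4; the arene comes unchanged from vanillin.

Assumption: the (R)-antipode of the diphosphine is taken to give the 6S lactone; if the first run shows the opposite sense, the (S)-antipode is used and nothing else changes.

**Route**

Step 1
Reactants: 1 triacetic acid lactone (4-hydroxy-6-methyl-2H-pyran-2-one); 2 1-bromooctane
Product: 5 4-hydroxy-6-nonyl-2H-pyran-2-one, via dilithium pyranone dianion 3 (not isolated), via lithium 6-nonylpyranolate 4 (not isolated)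
Conditions: LiN(i-Pr)2 (commercial solution, 2.2 equiv), THF/DMPU, −78 °C; then 2 (1.1 equiv), −78 °C → rt; 1 M HCl work-up
Reagents that add atoms: none
Why: The O4/C7 dianion is alkylated by the primary bromide only at the exocyclic carbon, because attack there keeps the pyranone conjugation and the oxido site is a far weaker nucleophile (lateral dianion alkylation, SN2).

Step 2
Reactants: 5 4-hydroxy-6-nonyl-2H-pyran-2-one; 6 vanillin (4-hydroxy-3-methoxybenzaldehyde)
Product: 8 4-hydroxy-3-(4-hydroxy-3-methoxybenzyl)-6-nonyl-2H-pyran-2-one, via benzylidene pyrandione 7 (not isolated)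
Conditions: Hantzsch ester (diethyl 2,6-dimethyl-1,4-dihydropyridine-3,5-dicarboxylate, 1.1 equiv), L-proline (20 mol %), EtOH, 40 °C
Reagents that add atoms: none
Why: Proline-catalysed Knoevenagel condensation at the nucleophilic C3 gives the arylidene dione, which the Hantzsch ester reduces by hydride transfer before a second pyranone can add (three-component reductive alkylation); the free phenol is tolerated.

Step 3
Reactants: 8 4-hydroxy-3-(4-hydroxy-3-methoxybenzyl)-6-nonyl-2H-pyran-2-one
Product: 9 (6S)-4-hydroxy-3-(4-hydroxy-3-methoxybenzyl)-6-nonyl-5,6-dihydro-2H-pyran-2-one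
Conditions: Ru(OAc)2[(R)-3,5-tBu-MeOBIPHEP] (0.5 mol %), HBF4·OEt2 (1 mol %), H2 (60 bar), i-PrOH, 60 °C; recrystallise
Reagents that add atoms: none
Why: Cationic ruthenium–biaryl diphosphine catalysts hydrogenate only the C5=C6 bond of 3,6-disubstituted 4-hydroxy-2-pyranones and leave the C3=C4 enol of the resulting β-keto lactone. The chiral diphosphine fixes the face to which H2 is delivered, so C6 is set as S (enantioselective dearomatizing hydrogenation), and crystallisation of the lactone raises the ee. The ligand is (R)-(6,6'-dimethoxybiphenyl-2,2'-diyl)bis[bis(3,5-di-tert-butylphenyl)phosphane].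

Step 4
Reactants: 9 (6S)-4-hydroxy-3-(4-hydroxy-3-methoxybenzyl)-6-nonyl-5,6-dihydro-2H-pyran-2-one
Product: 11 (5S)-5-hydroxy-1-(4-hydroxy-3-methoxyphenyl)tetradecan-3-one [(S)-[10]-gingerol], via ring-opened β-keto acid 10 (not isolated)
Conditions: 1,4-dioxane/H2O (1:1), N2, 80 °C
Reagents that add atoms: none
Why: Water opens the δ-lactone to the β-keto acid, which loses CO2 through the usual six-membered transition state (hydrolytic decarboxylation of a β-keto lactone, as the parent 6-methyl dihydropyranone does in warm water). The medium stays weakly acidic, where the β-hydroxy ketone neither dehydrates nor undergoes retro-aldol cleavage, and no bond to C5 is touched.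

Step 5
Reactants: 11 (5S)-5-hydroxy-1-(4-hydroxy-3-methoxyphenyl)tetradecan-3-one
Product: 13 (5S)-1-(4-hydroxy-3-methoxyphenyl)-3-oxotetradecan-5-yl acetate (target), via gingerol diacetate 12 (not isolated)
Conditions: Ac2O (3 equiv), pyridine, DMAP (cat.), CH2Cl2, 0 °C → rt; MeOH quench; then NH4OAc (8 equiv), MeOH/H2O (4:1), rt
Reagents that add atoms: acetic anhydride, CC(=O)OC(C)=O
Why: Ac2O/pyridine acetylates both hydroxyls (O-acylation). Buffered NH4OAc then cleaves only the aryl acetate by ammonolysis at neutral pH, where the secondary alkyl acetate is inert and the β-acetoxy ketone does not eliminate, so the C5 configuration is retained.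

**Compound list**

1 | triacetic acid lactone (4-hydroxy-6-methyl-2H-pyran-2-one) | CC1=CC(O)=CC(=O)O1 | starting material
2 | 1-bromooctane | CCCCCCCCBr | starting material
3 | dilithium dianion of 1 (4-oxido, 6-methylide) | [Li+].[Li+].[CH2-]C1=CC([O-])=CC(=O)O1 | intermediate (not isolated)
4 | lithium 6-nonyl-2-oxo-2H-pyran-4-olate | [Li+].CCCCCCCCCC1=CC([O-])=CC(=O)O1 | intermediate (not isolated)
5 | 4-hydroxy-6-nonyl-2H-pyran-2-one | CCCCCCCCCC1=CC(O)=CC(=O)O1 | intermediate
6 | vanillin (4-hydroxy-3-methoxybenzaldehyde) | COc1cc(C=O)ccc1O | starting material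
7 | 3-(4-hydroxy-3-methoxybenzylidene)-6-nonyl-2H-pyran-2,4(3H)-dione (alkene geometry irrelevant) | CCCCCCCCCC1=CC(=O)C(=Cc2ccc(O)c(OC)c2)C(=O)O1 | intermediate (not isolated)
8 | 4-hydroxy-3-(4-hydroxy-3-methoxybenzyl)-6-nonyl-2H-pyran-2-one | CCCCCCCCCC1=CC(O)=C(Cc2ccc(O)c(OC)c2)C(=O)O1 | intermediate
9 | (6S)-4-hydroxy-3-(4-hydroxy-3-methoxybenzyl)-6-nonyl-5,6-dihydro-2H-pyran-2-one | CCCCCCCCC[C@H]1CC(O)=C(Cc2ccc(O)c(OC)c2)C(=O)O1 | intermediate
10 | (5S)-5-hydroxy-2-(4-hydroxy-3-methoxybenzyl)-3-oxotetradecanoic acid (both C2 epimers) | CCCCCCCCC[C@H](O)CC(=O)C(Cc1ccc(O)c(OC)c1)C(O)=O | intermediate (not isolated)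
11 | (5S)-5-hydroxy-1-(4-hydroxy-3-methoxyphenyl)tetradecan-3-one, (S)-[10]-gingerol | CCCCCCCCC[C@H](O)CC(=O)CCc1ccc(O)c(OC)c1 | intermediate
12 | (5S)-1-(4-acetoxy-3-methoxyphenyl)-3-oxotetradecan-5-yl acetate | CCCCCCCCC[C@@H](CC(=O)CCc1ccc(OC(C)=O)c(OC)c1)OC(C)=O | intermediate (not isolated)
13 | (5S)-1-(4-hydroxy-3-methoxyphenyl)-3-oxotetradecan-5-yl acetate | CCCCCCCCC[C@@H](CC(=O)CCc1ccc(O)c(OC)c1)OC(C)=O | target

**Step count**

Total steps: 5. Longest linear sequence: 5 steps (1 → 5 → 8 → 9 → 11 → 13).

**Steps most likely to fail, and fallbacks**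

Step 1 (lateral alkylation of the dianion). The dilithium salt is poorly soluble and an unactivated bromide reacts slowly, so low conversion or polyalkylation is possible. Step 4 is judged safer than this because the parent lactone shows the same ring opening. The fallback sets out from 1 and replaces the dianion by a monoanion of the O-protected pyranone. Methylation of 1 (Me2SO4, K2CO3, acetone, reflux) gives 4-methoxy-6-methyl-2H-pyran-2-one F1. Lithiation of its methyl group (LiN(i-Pr)2, 1.1 equiv, THF/DMPU, −78 °C) and alkylation with 2 gives 4-methoxy-6-nonyl-2H-pyran-2-one F2. Iodotrimethylsilane (MeCN, 50 °C) cleaves the enol methyl ether to 4-(trimethylsilyloxy)-6-nonyl-2H-pyran-2-one F3, which a cold aqueous work-up converts to 5, where the route is rejoined.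

Step 3 (key hydrogenation). The 3-arylmethyl group and the free phenol may lower rate or ee compared with simple 3,6-dialkyl pyranones. The fallback sets out from 5 and sets the stereocentre before the arene is attached, with a different catalyst class. Compound 5 is hydrogenated over Pd/TiO2 modified with a cinchona alkaloid (cinchonidine or cinchonine, whichever gives 6S; H2, i-PrOH, rt), a modifier-directed heterogeneous hydrogenation known for the 6-methyl parent. This gives (6S)-4-hydroxy-6-nonyl-5,6-dihydro-2H-pyran-2-one F4, which is recrystallised to raise the ee. The reductive alkylation of step 2 (6, Hantzsch ester, L-proline, EtOH) is then run on F4; C3 of the β-keto lactone is still the nucleophile and C6 cannot epimerise. This gives 9, where the route is rejoined.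

Step 5 (diacetylation and selective release of the phenol). The β-acetoxy ketone may eliminate to the enone under the basic acetylation, or the ammonolysis may be incomplete or unselective. The fallback sets out from 11 and separates the two hydroxyls with a protecting group. The phenol alone is benzylated (BnBr, K2CO3, acetone, rt) to give (5S)-1-[4-(benzyloxy)-3-methoxyphenyl]-5-hydroxytetradecan-3-one F5. Acetylation of the only remaining hydroxyl (Ac2O, pyridine, 0 °C) gives (5S)-1-[4-(benzyloxy)-3-methoxyphenyl]-3-oxotetradecan-5-yl acetate F6. Neutral hydrogenolysis (H2, 1 atm, Pd/C, EtOAc, rt) removes the benzyl group and gives 13 directly.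

**Further compounds**

F1 | step 1 | 4-methoxy-6-methyl-2H-pyran-2-one | CC1=CC(OC)=CC(=O)O1
F2 | step 1 | 4-methoxy-6-nonyl-2H-pyran-2-one | CCCCCCCCCC1=CC(OC)=CC(=O)O1
F3 | step 1 | 4-(trimethylsilyloxy)-6-nonyl-2H-pyran-2-one | CCCCCCCCCC1=CC(O[Si](C)(C)C)=CC(=O)O1
F4 | step 3 | (6S)-4-hydroxy-6-nonyl-5,6-dihydro-2H-pyran-2-one | CCCCCCCCC[C@H]1CC(O)=CC(=O)O1
F5 | step 5 | (5S)-1-[4-(benzyloxy)-3-methoxyphenyl]-5-hydroxytetradecan-3-one | CCCCCCCCC[C@H](O)CC(=O)CCc1ccc(OCc2ccccc2)c(OC)c1
F6 | step 5 | (5S)-1-[4-(benzyloxy)-3-methoxyphenyl]-3-oxotetradecan-5-yl acetate | CCCCCCCCC[C@@H](CC(=O)CCc1ccc(OCc2ccccc2)c(OC)c1)OC(C)=O
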